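(All runs come from a simulation for substances that don't exist; the scatter is artificial.)

The rate asked for cannot be read straight off the runs: the fixed amount of target, 4.00 mM, lies below the first reading of each run, so it has to be reasoned out.

| flask | starting material | reagent | time |
|---|---|---|---|
| maple | 200 mM | 220 mM |  |
| elm | 200 mM | 660 mM |  |
| larch | 400 mM | 220 mM |  |
| oak | 60.0 mM | 80.0 mM | 160 s |

| maple run: time / s | maple run: [target] / mM | elm run: time / s | elm run: [target] / mM | larch run: time / s | larch run: [target] / mM |
|---|---|---|---|---|---|
| 9.1 | 5.0 | 9.1 | 8.7 | 9.1 | 8.9 |
| 28 | 25.3 | 28 | 31.1 | 28 | 49.2 |
| 53 | 47.3 | 53 | 44.2 | 53 | 89.6 |
| 84 | 64.4 | 84 | 49.5 | 84 | 121.9 |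
| 120 | 76.5 | 120 | 48.0 | 120 | 143.2 |
| 160 | 79.9 | 160 | 40.8 | 160 | 155.1 |

(each reading ± 1 mM)

- order of the initial rate in [starting material], near the charge of the maple run, the rate being that where two percent of its starting material are target (one fixed amount of target, the same in the runs compared)
- order of the initial rate in [reagent], near the charge of the maple run, the rate being that where two percent of its starting material are target
- target in the oak run at 160 s, as a share of the starting material charged

- Overall: starting material + reagent -> target.
- Constant volume, constant temperature.
- "The second partner" is reagent.
- An order is taken over about fifteen percent of the charge, up and down.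

A first estimate for starting material uses the slopes between the first two readings: 2.13 mM/s in the larch run and 1.07 mM/s in the maple run. That is a ratio of 1.99 for twice the charge, so the order looks like 1. But those slopes belong to one time, not to one amount of target.

Counted as shares of the charge, the two curves nearly coincide: at 53 s, c(target) is 23.6 % of the charge in the maple run and 22.4 % in the larch run. The useful clock is therefore the quarter time, the time at which target reaches a quarter of the starting material charged, which interpolation puts at 57.9 s in the maple run.

The fixed amount, however, is 1.00 % of the charge in the larch run, half the maple run's 2.00 %, so the larch run is caught earlier in its lag (induction period). The maple run shows that lag: its mean rate up to the first reading, 0.549 mM/s, is lower than 1.07 mM/s. Where target grows with the square of time and in proportion to the charge, the rate at one fixed amount of target goes with the square root of the charge, and the order falls to 0.5. The reckoning here takes the middle, 0.750.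

For reagent, the first readings of the elm and maple runs give 0.504 at one time and, by the same root, 0.252 at one amount.

That elm-to-maple ratio drifts, from 1.74 at the first reading to 0.511 at 160 s, so extra reagent helps early and costs late. The oak flask, with less reagent, should then start slower but lose less, and the reckoning here stays near the maple share, 40.0 %.

The forecast gives 0.9, 0.4 and 33 %, holding that “Oak, with less reagent, runs on a slower clock”.

The flask gives 0.66, 0.41 and 39.9 %.

starting material → intermediate (0.009290 /s); intermediate + reagent → target (0.4010 /M/s); intermediate → side product (0.005240 /s); starting material → decomposed substrate (0.004340 /s); target + reagent → side product (0.02230 /M/s) The loss of target with reagent to side product moves the readings by 28 in units of the scatter. At 160 s, which is 2.76 maple quarter times, the oak flask stands at 39.9 % against the maple reading of 40.0 %. The larch run reaches its quarter at 60.8 s, 1.05 times the maple quarter time of 57.9 s.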